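**Remarks on the chemistry (assumptions)**

- The target has no stereocentre, and its biaryl axis (one OH and one CH2 group ortho to it) is taken as freely rotating. All chiral intermediates are therefore racemates or diastereomer mixtures by design.
- The connectivity of the annulation partners and of the annulation product was checked atom by atom against ring A and needed no correction. The aldehyde α-carbon becomes the arm-bearing ring carbon, and the benzylic carbon of the ketone becomes the aryl-bearing ring carbon.
- The ring B catechol is carried as two benzyl ethers and the two-carbon acyl unit as an ethyl ester. The first allows a neutral last step and a protected starting material that can be bought. The second gives the N-methoxy-N-methylamide without an acid cleavage.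
- Compounds 1, 3 and 11 and a THF solution of BrZnCH2CO2Et are taken as purchasable.

## Structural features

Isoplagilin (21) is an open-chain bis(bibenzyl). Two catechol rings, A and B, are joined directly by a biaryl bond, and each carries a 2-(3-methoxyphenyl)ethyl arm, so the core is a biphenyl-2,3,3',4'-tetraol with arms at C5 and C6'. On ring A the biaryl carbon C1 lies next to the C2 hydroxyl, and the arm at C5 is meta to the biaryl bond and para to the C2 hydroxyl. On ring B the arm at C6' is ortho to the biaryl bond, and the two hydroxyls at C3' and C4' are para to the arm carbon and to the biaryl carbon. There is no stereocentre in the target. Stereocentres appear only in passing (C4 of the cyclohexenone 16, and C4 and C6 of 18 in a 1,3-relation) and all are erased on aromatization. The fragile parts are the two free catechols, which oxidize easily to ortho-quinones in air and base, and the two aryl methyl ethers, which must survive while four phenolic oxygens are unmasked. This rules out methyl ethers as catechol protection and any late Lewis-acid demethylation. The real difficulty is regiochemical: ring A is 1,2,3,5-tetrasubstituted and sits on a hindered, electron-rich biaryl bond. The key step uses the fact that ring A is the dienol tautomer of a cyclohex-3-ene-1,2-dione. Ring A C1 (aryl-bearing) can be the α-carbon and ring A C5 (arm-bearing) the γ-carbon of a cyclohex-2-enone. The biaryl bond is then never made by coupling; it is carried in as the aryl–CH2 bond of a ring B benzyl ketone, around which ring A is built by Michael–aldol annulation.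

## Logic of the disconnections

**21 from 20.** Only the two O–CH2Ph bonds on ring B are cut. Unmasking the second catechol last means that no earlier compound carries more than one free catechol. The forward step must cleave benzyl ethers and leave aryl methyl ethers alone; hydrogenolysis does this because 20 holds no other reducible group.

**20 from 18 through 19.** No skeletal bond is cut. Ring A of 20 is rewritten as its diketo tautomer 19, and one carbonyl group of 19 is traced back to the secondary alcohol of 18. An aromatic substitution pattern thus becomes carbonyl chemistry on a six-membered ring. The forward step needs an oxidant for the carbinol that does not attack the catechol formed by tautomerization, and a base for the two enolizations.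

**18 from 16 through 17.** The C–O bond at the α'-carbon (C6) is cut, which leaves ring A as a cyclohexenone with a single oxygen. The forward step needs deprotonation at the C6 methylene and not at the C4 methine, and an electrophilic oxygen source. The configuration at C6 need not be controlled.

**16 from 13 and 10 through 14 and 15.** Two ring bonds are cut: the C2=C3 double bond (retro-aldol condensation) and the C4–C5 single bond (retro-Michael). Two ring carbons then come from 13 and four from 10, and each half already carries one arm. The biaryl bond of 21 is the aryl–CH2 bond already present in 10. The forward step requires the cross-Michael addition to outrun self-condensation of either partner. Closure through the benzylic carbon is guaranteed by ring size.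

**13 from 11 through 12.** Only the oxidation level changes. The forward step needs a reduction that stops at the aldehyde.

**10 from 8 through 9.** The bond between the carbonyl carbon and the vinyl group is cut. The enone is the least stable compound of the route, so it is unmasked one step before it is consumed. The forward step needs a single addition of the vinyl nucleophile and an isolation in which the released amine cannot add to the enone.

**8 from 7, and 7 from 6.** First the acyl C–N bond is exchanged for the ester, then the bond between ring B and its CH2 group is cut. The second cut attaches a two-carbon acyl unit to an aryl bromide under non-basic conditions. The ethyl ester is chosen so that 8 forms in one step with no acid cleavage. The forward step needs oxidative addition to an electron-rich bromide that has an ortho alkyl group.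

**6 from 5, and 5 from 2 and 3 through 4.** The ring B arm is cut at its central C–C bond after the double bond is put back. The olefination joins the anisole ring to ring B at carbons that bear no other function. The reduction of 5 must spare the C–Br bond and the benzyl ethers, which rules out Pd-catalysed hydrogenation.

**2 from 1.** The C–Br bond is cut. 1 is bought with the catechol already benzylated, which saves a demethylation and a re-protection. The forward step needs bromination para to the C3 oxygen.

## Other disconnections considered

**Alternative 1:** Ring A is opened at C2–C1 (inner oxygenated carbon to aryl-bearing carbon) and at C5–C6 (arm-bearing carbon to the unsubstituted carbon next to the biaryl bond). This gives a four-carbon pyrone, 3,4-bis(benzyloxy)-6-[2-(3-methoxyphenyl)ethyl]-2H-pyran-2-one A1, and a two-carbon ring B ynoate, methyl 3-{4,5-bis(benzyloxy)-2-[2-(3-methoxyphenyl)ethyl]phenyl}prop-2-ynoate A2. In the forward direction A1 would add A2 across pyrone C3 and C6 in a thermal Diels–Alder reaction. The bridged lactone would then lose its O–C(=O) bridge by decarboxylative cycloreversion and give the aromatic biaryl benzoate A3, with the ester on the carbon that is CH in 21.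
- In favour: ring A arrives aromatic with both oxygens in place, so no enolate oxidation and no tautomerization are needed. The biaryl bond is again not made by cross-coupling, which makes it the equal of the chosen plan on that point. It avoids the air-sensitive oxidation sequence, and there it is the better plan.
- Against: the regiochemistry depends on how two opposing benzyloxy groups polarize an unsymmetrical diene towards an ynoate whose electrophilic carbon carries a bulky ortho-substituted aryl group. The wrong pairing (C3 to the ester-bearing carbon) cannot be excluded, whereas in the chosen plan ring size alone fixes the connectivity. The cycloaddition must also create a biaryl bond flanked by three ortho substituents at the high temperatures such reactions usually need. The activating ester must then be removed from a doubly ortho-substituted position by hydrolysis and protodecarboxylation, two steps that add nothing to the skeleton.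
- Step economy: A1 would come from a simple pyrone by C3 oxygenation, benzylation and chain extension, and A2 from 6. With cycloaddition, ester removal and debenzylation the sequence is expected to equal the chosen one or exceed it by one to two steps, with a less predictable key step.

**Alternative 2:** The two aryl–CH2 bonds of the arms are cut (ring A C5 and ring B C6' to their bridge carbons). This leaves the bare core biphenyl-2,3,3',4'-tetraol A4 and two molecules of 3-methoxyphenylacetic acid A5. The forward step is a twofold Friedel–Crafts (Fries-type) acylation of A4 by A5 in a boron Lewis acid medium to the bis(deoxybenzoin) A6, followed by reduction of both aryl ketones to CH2.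
- In favour: it is by far the shortest plan. It needs no protecting groups, both arms come from one cheap reagent, and each ring is deactivated after its first acylation. On step count and protecting-group economy it is clearly better than the chosen plan.
- Against: everything depends on innate directing effects. On ring A the acyl group must enter C5 (para to the C2 hydroxyl) and not C6 or C4. On ring B it must enter C6', the most hindered position, and not C5' or C2', which lie ortho to oxygen and are favoured by chelation. The anisole ring of A5 is itself a good acyl acceptor, so self-condensation of the reagent would compete. A4 would itself require a biaryl coupling of two protected catechols and a deprotection, and the double benzylic deoxygenation must be done on a compound with two free catechols.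
- Comparison: the chosen plan fixes every substituent position by bond construction and avoids any biaryl coupling. This plan asks an electrophilic substitution to choose correctly twice. It wins on length only if both regiochemical questions resolve favourably.

**Alternative 3:** The bond from ring B C6' to its bridge carbon is cut, and the bridge carbon is tied temporarily to the ring A oxygen at C2. The forward key step combines the biaryl phenol 3,3',4'-tris(benzyloxy)-5-[2-(3-methoxyphenyl)ethyl]biphenyl-2-ol A7 with 3-methoxyphenylacetaldehyde dimethyl acetal A8 under acid. Acetal exchange, ionization to an aryloxycarbenium ion and attack by ring B at C6' (para to the 3'-benzyloxy group) would close the 6H-benzo[c]chromene A9. Hydrogenolysis would then cleave the benzylic C6–O bond of the pyran and the three benzyl ethers and give 21.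
- In favour: the phenol next to the biaryl bond serves as a traceless tether, so the arm is delivered to ring B intramolecularly and only to a position ortho to the biaryl bond. All intermediates are robust benzyl-protected aromatics, with no polymerizable enone and no oxidation in the presence of a nascent catechol. On robustness of intermediates it is better than the chosen plan. Its endgame, a single hydrogenolysis, is at least the equal.
- Against: A7 needs exactly the hindered, electron-rich biaryl cross-coupling that the chosen plan avoids, plus one phenol differentiated from three benzylated ones. An oxocarbenium ion from an arylacetaldehyde can lose a proton to a conjugated styryl ether and is only weakly stabilized by an aryloxy group. Ring B C2' is a second possible site of attack. Reductive opening of the cyclic benzylic aryl ether is expected to be slower than O-debenzylation.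
- Step economy: about equal. The ring A arm must be built separately by olefination and reduction as in steps 2 and 3, followed by biaryl coupling, selective unmasking, cyclization and hydrogenolysis.

Key step: step 8

## Route

Step 1
Reactants: 1 3,4-bis(benzyloxy)benzaldehyde
Product: 2 4,5-bis(benzyloxy)-2-bromobenzaldehyde
Conditions: Br2, NaOAc, AcOH, rt
Reagents that add atoms: bromine, BrBr
Why: Electrophilic aromatic bromination; the C3 benzyloxy group directs to its para position (C6, ortho to the formyl group), as is usual for 3,4-dialkoxybenzaldehydes, and the acetate buffer removes HBr so the benzyl ethers survive.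

Step 2
Reactants: 2 4,5-bis(benzyloxy)-2-bromobenzaldehyde; 3 (3-methoxybenzyl)triphenylphosphonium chloride
Product: 5 1,2-bis(benzyloxy)-4-bromo-5-[2-(3-methoxyphenyl)ethenyl]benzene (E/Z mixture), via phosphorus ylide 4 (not isolated)
Conditions: KOtBu, THF, 0 °C → rt
Reagents that add atoms: none
Why: Wittig olefination of an aromatic aldehyde with a semi-stabilized benzylic ylide; the E/Z mixture does not matter because the double bond is saturated in the next step, and the aryl bromide is inert to the ylide.

Step 3
Reactants: 5 1,2-bis(benzyloxy)-4-bromo-5-[2-(3-methoxyphenyl)ethenyl]benzene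
Product: 6 1,2-bis(benzyloxy)-4-bromo-5-[2-(3-methoxyphenyl)ethyl]benzene
Conditions: TsNHNH2 (excess, in portions), NaOAc, DME/H2O, reflux
Reagents that add atoms: none
Why: Diimide reduction (concerted syn transfer of two hydrogens from HN=NH generated by thermolysis of the sulfonyl hydrazide) saturates the stilbene and leaves the carbon–bromine bond and the benzyl ethers untouched; both would be at risk under Pd-catalysed hydrogenation.

Step 4
Reactants: 6 1,2-bis(benzyloxy)-4-bromo-5-[2-(3-methoxyphenyl)ethyl]benzene
Product: 7 ethyl {4,5-bis(benzyloxy)-2-[2-(3-methoxyphenyl)ethyl]phenyl}acetate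
Conditions: BrZnCH2CO2Et (THF solution), Pd2(dba)3 (cat.), XPhos, THF, 65 °C
Reagents that add atoms: (2-ethoxy-2-oxoethyl)zinc bromide, CCOC(=O)C[Zn]Br
Why: Negishi-type coupling of a Reformatsky reagent (Pd-catalysed α-arylation of a zinc ester enolate): oxidative addition of the bromide to zerovalent palladium, transmetallation and reductive elimination form the aryl–CH2 bond; the neutral zinc enolate avoids Claisen condensation and diarylation.

Step 5
Reactants: 7 ethyl {4,5-bis(benzyloxy)-2-[2-(3-methoxyphenyl)ethyl]phenyl}acetate
Product: 8 2-{4,5-bis(benzyloxy)-2-[2-(3-methoxyphenyl)ethyl]phenyl}-N-methoxy-N-methylacetamide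
Conditions: MeNH(OMe)·HCl, iPrMgCl, THF, −20 → 0 °C
Reagents that add atoms: N,O-dimethylhydroxylamine hydrochloride, CNOC.Cl
Why: Direct aminolysis of the ethyl ester by the magnesium amide of N,O-dimethylhydroxylamine (Weinreb amide formation); the amide anion is a good nucleophile but a weak base, so the acidic arylacetate is acylated and not merely enolized, and no acid step is needed.

Step 6
Reactants: 8 2-{4,5-bis(benzyloxy)-2-[2-(3-methoxyphenyl)ethyl]phenyl}-N-methoxy-N-methylacetamide
Product: 10 1-{4,5-bis(benzyloxy)-2-[2-(3-methoxyphenyl)ethyl]phenyl}but-3-en-2-one, via magnesium chelate 9 (not isolated)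
Conditions: CH2=CHMgBr, THF, −78 → 0 °C; inverse quench into cold 1 M HCl; crude product (trace BHT) used at once
Reagents that add atoms: vinylmagnesium bromide, C=C[Mg]Br
Why: Weinreb ketone synthesis; the chelated adduct 9 survives until the quench, so the Grignard reagent adds only once, and pouring into cold acid protonates the released N,O-dimethylhydroxylamine before it can add to the new enone.

Step 7
Reactants: 11 4-(3-methoxyphenyl)butanoic acid
Product: 13 4-(3-methoxyphenyl)butanal, via acid chloride 12 (not isolated)
Conditions: (COCl)2, cat. DMF, CH2Cl2, 0 °C → rt, evaporate; LiAlH(OtBu)3, THF, −78 °C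
Reagents that add atoms: none
Why: Acid chloride formation followed by partial reduction with the hindered hydride LiAlH(OtBu)3, which at low temperature reduces acyl chlorides much faster than aldehydes; the aryl methyl ether is inert, and 13 is used in excess in step 8, so a moderate return is tolerable.

Step 8
Reactants: 13 4-(3-methoxyphenyl)butanal; 10 1-{4,5-bis(benzyloxy)-2-[2-(3-methoxyphenyl)ethyl]phenyl}but-3-en-2-one
Product: 16 2-{4,5-bis(benzyloxy)-2-[2-(3-methoxyphenyl)ethyl]phenyl}-4-[2-(3-methoxyphenyl)ethyl]cyclohex-2-en-1-one (racemic), via enamine 14 (not isolated), via keto aldehyde 15 (not isolated)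
Conditions: 13 (excess), pyrrolidine, 4 Å MS, PhMe, 0 °C → rt, evaporate; 10 (slow addition), MeCN, 0 °C → rt; AcOH, NaOAc, H2O, 70 °C
Reagents that add atoms: none
Why: The preformed enamine 14 adds through its β-carbon to the unsubstituted terminus of the vinyl ketone 10 (enamine Michael addition), and the aqueous acetate buffer hydrolyses the adduct to the 1,5-keto aldehyde 15. In the same pyrrolidinium acetate medium the benzylic α-carbon of the ketone, activated by both the carbonyl group and ring B, attacks the aldehyde (free or as its iminium ion), and the aldol or Mannich adduct eliminates water or amine by an E1cB path to give the conjugated enone 16. The closest known reaction type is the enamine (amine-mediated) Robinson annulation of aldehydes with vinyl ketones to 4-substituted cyclohex-2-enones. Ring A closes by a 6-(enolendo)-exo-trig aldol addition followed by dehydration. The only stereocentre, C4, is set in the Michael step with no controlling element, so 16 is racemic; this is intended, because C4 becomes an aromatic carbon in step 10. Regioselectivity of the closure is secured by the substrate, since attack from the other ketone α-carbon, or from the aldehyde α-carbon onto the ketone, would give four-membered rings. Chemoselectivity (cross-Michael addition before self-condensation of either partner) is secured by complete pre-formation of the enamine, removal of free amine, an excess of 13 and slow addition of 10. The double bond ends in conjugation with the carbonyl group, which places ring B on the α-carbon and the arm on the γ-carbon, as ring A requires.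

Step 9
Reactants: 16 2-{4,5-bis(benzyloxy)-2-[2-(3-methoxyphenyl)ethyl]phenyl}-4-[2-(3-methoxyphenyl)ethyl]cyclohex-2-en-1-one
Product: 18 2-{4,5-bis(benzyloxy)-2-[2-(3-methoxyphenyl)ethyl]phenyl}-6-hydroxy-4-[2-(3-methoxyphenyl)ethyl]cyclohex-2-en-1-one (cis/trans mixture of racemates), via sodium dienolate 17 (not isolated)
Conditions: NaN(SiMe3)2, THF, −78 °C; 2-(phenylsulfonyl)-3-phenyloxaziridine, −78 °C; aq. NH4Cl
Reagents that add atoms: 2-(phenylsulfonyl)-3-phenyloxaziridine, O=S(=O)(N1OC1c1ccccc1)c1ccccc1
Why: Kinetic deprotonation at the α'-methylene (C6) with a hindered amide base gives the cross-conjugated dienolate 17, which is hydroxylated at carbon by the N-sulfonyloxaziridine (Davis enolate oxidation); the new carbinol centre forms as a cis/trans mixture relative to C4, which is immaterial because both centres become sp2 in step 10.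

Step 10
Reactants: 18 2-{4,5-bis(benzyloxy)-2-[2-(3-methoxyphenyl)ethyl]phenyl}-6-hydroxy-4-[2-(3-methoxyphenyl)ethyl]cyclohex-2-en-1-one
Product: 20 3-{4,5-bis(benzyloxy)-2-[2-(3-methoxyphenyl)ethyl]phenyl}-5-[2-(3-methoxyphenyl)ethyl]benzene-1,2-diol, via ene-dione 19 (not isolated)
Conditions: (COCl)2, DMSO, CH2Cl2, −78 °C; Et3N, −78 → 0 °C; degassed aq. NH4Cl, under Ar
Reagents that add atoms: none
Why: Swern oxidation of the α-hydroxy ketone gives the 1,2-dione 19, the keto tautomer of a catechol; the Et3N already present removes first a proton of the CH2 next to the new carbonyl and then the ring CH that bears the arm, and aromatization drives both enolizations to 20 and erases both stereocentres. Activated DMSO at low temperature is chosen because it does not oxidize phenols to quinones.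

Step 11
Reactants: 20 3-{4,5-bis(benzyloxy)-2-[2-(3-methoxyphenyl)ethyl]phenyl}-5-[2-(3-methoxyphenyl)ethyl]benzene-1,2-diol
Product: 21 isoplagilin, 5,6'-bis[2-(3-methoxyphenyl)ethyl]biphenyl-2,3,3',4'-tetraol
Conditions: H2 (1 atm), 10 % Pd/C, EtOAc/MeOH, rt; filtration under Ar
Reagents that add atoms: none
Why: Catalytic hydrogenolysis of the two aryl benzyl ethers; aryl methyl ethers, the bibenzyl CH2 groups and the catechols are inert, and the neutral, base-free conditions suit the oxidation-prone tetraol.

## Compound list

1 | 3,4-bis(benzyloxy)benzaldehyde | O=Cc1ccc(OCc2ccccc2)c(OCc2ccccc2)c1 | starting material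
2 | 4,5-bis(benzyloxy)-2-bromobenzaldehyde | O=Cc1cc(OCc2ccccc2)c(OCc2ccccc2)cc1Br | intermediate
3 | (3-methoxybenzyl)triphenylphosphonium chloride | COc1cccc(C[P+](c2ccccc2)(c2ccccc2)c2ccccc2)c1.[Cl-] | starting material
4 | (3-methoxybenzylidene)triphenylphosphorane | COc1cccc(C=P(c2ccccc2)(c2ccccc2)c2ccccc2)c1 | intermediate (not isolated)
5 | 1,2-bis(benzyloxy)-4-bromo-5-[2-(3-methoxyphenyl)ethenyl]benzene (E/Z mixture) | COc1cccc(C=Cc2cc(OCc3ccccc3)c(OCc3ccccc3)cc2Br)c1 | intermediate
6 | 1,2-bis(benzyloxy)-4-bromo-5-[2-(3-methoxyphenyl)ethyl]benzene | COc1cccc(CCc2cc(OCc3ccccc3)c(OCc3ccccc3)cc2Br)c1 | intermediate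
7 | ethyl {4,5-bis(benzyloxy)-2-[2-(3-methoxyphenyl)ethyl]phenyl}acetate | CCOC(=O)Cc1cc(OCc2ccccc2)c(OCc2ccccc2)cc1CCc1cccc(OC)c1 | intermediate
8 | 2-{4,5-bis(benzyloxy)-2-[2-(3-methoxyphenyl)ethyl]phenyl}-N-methoxy-N-methylacetamide | CON(C)C(=O)Cc1cc(OCc2ccccc2)c(OCc2ccccc2)cc1CCc1cccc(OC)c1 | intermediate
9 | bromomagnesium 1-{4,5-bis(benzyloxy)-2-[2-(3-methoxyphenyl)ethyl]phenyl}-2-[methoxy(methyl)amino]but-3-en-2-olate (chelated tetrahedral adduct, racemic) | C=CC(O[Mg]Br)(Cc1cc(OCc2ccccc2)c(OCc2ccccc2)cc1CCc1cccc(OC)c1)N(C)OC | intermediate (not isolated)
10 | 1-{4,5-bis(benzyloxy)-2-[2-(3-methoxyphenyl)ethyl]phenyl}but-3-en-2-one | C=CC(=O)Cc1cc(OCc2ccccc2)c(OCc2ccccc2)cc1CCc1cccc(OC)c1 | intermediate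
11 | 4-(3-methoxyphenyl)butanoic acid | COc1cccc(CCCC(=O)O)c1 | starting material
12 | 4-(3-methoxyphenyl)butanoyl chloride | COc1cccc(CCCC(=O)Cl)c1 | intermediate (not isolated)
13 | 4-(3-methoxyphenyl)butanal | COc1cccc(CCCC=O)c1 | intermediate
14 | (E)-1-[4-(3-methoxyphenyl)but-1-en-1-yl]pyrrolidine | COc1cccc(CC/C=C/N2CCCC2)c1 | intermediate (not isolated)
15 | 6-{4,5-bis(benzyloxy)-2-[2-(3-methoxyphenyl)ethyl]phenyl}-2-[2-(3-methoxyphenyl)ethyl]-5-oxohexanal (racemic) | O=CC(CCc1cccc(OC)c1)CCC(=O)Cc1cc(OCc2ccccc2)c(OCc2ccccc2)cc1CCc1cccc(OC)c1 | intermediate (not isolated)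
16 | 2-{4,5-bis(benzyloxy)-2-[2-(3-methoxyphenyl)ethyl]phenyl}-4-[2-(3-methoxyphenyl)ethyl]cyclohex-2-en-1-one (racemic) | O=C1CCC(CCc2cccc(OC)c2)C=C1c1cc(OCc2ccccc2)c(OCc2ccccc2)cc1CCc1cccc(OC)c1 | intermediate
17 | sodium 6-{4,5-bis(benzyloxy)-2-[2-(3-methoxyphenyl)ethyl]phenyl}-4-[2-(3-methoxyphenyl)ethyl]cyclohexa-1,5-dien-1-olate (racemic) | [Na+].[O-]C1=CCC(CCc2cccc(OC)c2)C=C1c1cc(OCc2ccccc2)c(OCc2ccccc2)cc1CCc1cccc(OC)c1 | intermediate (not isolated)
18 | 2-{4,5-bis(benzyloxy)-2-[2-(3-methoxyphenyl)ethyl]phenyl}-6-hydroxy-4-[2-(3-methoxyphenyl)ethyl]cyclohex-2-en-1-one (cis/trans mixture, each racemic) | O=C1C(O)CC(CCc2cccc(OC)c2)C=C1c1cc(OCc2ccccc2)c(OCc2ccccc2)cc1CCc1cccc(OC)c1 | intermediate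
19 | 3-{4,5-bis(benzyloxy)-2-[2-(3-methoxyphenyl)ethyl]phenyl}-5-[2-(3-methoxyphenyl)ethyl]cyclohex-3-ene-1,2-dione (racemic) | O=C1C(=O)CC(CCc2cccc(OC)c2)C=C1c1cc(OCc2ccccc2)c(OCc2ccccc2)cc1CCc1cccc(OC)c1 | intermediate (not isolated)
20 | 3-{4,5-bis(benzyloxy)-2-[2-(3-methoxyphenyl)ethyl]phenyl}-5-[2-(3-methoxyphenyl)ethyl]benzene-1,2-diol | COc1cccc(CCc2cc(O)c(O)c(-c3cc(OCc4ccccc4)c(OCc4ccccc4)cc3CCc3cccc(OC)c3)c2)c1 | intermediate
21 | isoplagilin, 5,6'-bis[2-(3-methoxyphenyl)ethyl]biphenyl-2,3,3',4'-tetraol | COc1cccc(CCc2cc(O)c(O)c(-c3cc(O)c(O)cc3CCc3cccc(OC)c3)c2)c1 | target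

## Step count and least certain steps

Total step count: 11. Longest linear sequence: 10 steps (steps 1 to 6, then 8 to 11); step 7 is a one-step side branch.

**Step 8 (key step).** The most likely failure is loss of the vinyl ketone by self-addition and polymerization before the enamine captures it, because 10 combines an unhindered acceptor with an acidic benzylic CH2. A second risk is stalling at the keto aldehyde stage with self-condensation of the aldehyde. The fallback separates the annulation from the introduction of ring B.
- It sets out from 13 and 6. The same enamine annulation of 13 with but-3-en-2-one, the standard partner, should give 4-[2-(3-methoxyphenyl)ethyl]cyclohex-2-en-1-one F1.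
- α-Iodination (I2, pyridine, CH2Cl2) should give 2-iodo-4-[2-(3-methoxyphenyl)ethyl]cyclohex-2-en-1-one F2.
- Bromide 6 is borylated (bis(pinacolato)diboron, Pd(dppf)Cl2, KOAc, dioxane, 90 °C) to 2-{4,5-bis(benzyloxy)-2-[2-(3-methoxyphenyl)ethyl]phenyl}-4,4,5,5-tetramethyl-1,3,2-dioxaborolane F3.
- Suzuki–Miyaura coupling of F2 with F3 (Pd(OAc)2, SPhos, K3PO4, THF/H2O) comes back to the route at 16.

**Step 6.** The most likely failure is conjugate addition of the released N,O-dimethylhydroxylamine, or of a second equivalent of the Grignard reagent, to the enone during the quench, and polymerization on concentration. The fallback does not isolate the enone.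
- It sets out from 8. The same Grignard addition is quenched with diethylamine and water, which captures the enone as the stable Mannich base 1-{4,5-bis(benzyloxy)-2-[2-(3-methoxyphenyl)ethyl]phenyl}-4-(diethylamino)butan-2-one F4.
- MeI converts this into 4-{4,5-bis(benzyloxy)-2-[2-(3-methoxyphenyl)ethyl]phenyl}-N,N-diethyl-N-methyl-3-oxobutan-1-aminium iodide F5.
- In the flask of step 8, F5 and iPr2NEt release the enone slowly in the presence of 14, so the route is rejoined at 10.

**Step 10.** The most likely failure is attack on the catechol as it forms, either S-alkylation or over-oxidation of the electron-rich catecholate by excess activated DMSO, or air oxidation during the basic phase. The fallback introduces the second oxygen after aromatization.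
- It sets out from 16. Aerobic dehydrogenation (Pd(O2CCF3)2, 2-(dimethylamino)pyridine, TsOH, O2, DMSO, 80 °C) should give the phenol 4',5'-bis(benzyloxy)-2',5-bis[2-(3-methoxyphenyl)ethyl]biphenyl-2-ol F6.
- IBX in DMF oxygenates the only free ortho position to the ortho-quinone 3-{4,5-bis(benzyloxy)-2-[2-(3-methoxyphenyl)ethyl]phenyl}-5-[2-(3-methoxyphenyl)ethyl]cyclohexa-3,5-diene-1,2-dione F7.
- Reduction in the same flask with Na2S2O4 comes back to the route at 20.

**Step 9.** The most likely failure is incomplete regiocontrol of enolization (deprotonation at the C4 methine to the extended dienolate) and addition of the enolate to the sulfonimine by-product. The fallback is the two-stage Rubottom oxidation.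
- It sets out from 16. LiN(iPr)2 and Me3SiCl in THF at −78 °C give the cross-conjugated silyl dienol ether {[6-{4,5-bis(benzyloxy)-2-[2-(3-methoxyphenyl)ethyl]phenyl}-4-[2-(3-methoxyphenyl)ethyl]cyclohexa-1,5-dien-1-yl]oxy}trimethylsilane F8.
- mCPBA with NaHCO3 in CH2Cl2 at −20 °C epoxidizes the silyl enol ether double bond, and a mild acid work-up comes back to the route at 18.

**Step 4.** The most likely failure is slow oxidative addition of the electron-rich, ortho-alkylated bromide, with protodebromination and decay of the zinc enolate taking over. The fallback uses no palladium.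
- It sets out from 6. Bromine–lithium exchange (nBuLi, THF, −78 °C) and allylation (CuI cat., allyl bromide) give 1,2-bis(benzyloxy)-4-[2-(3-methoxyphenyl)ethyl]-5-(prop-2-en-1-yl)benzene F9.
- Oxidative cleavage (K2OsO4·2H2O cat., NaIO4, 2,6-lutidine, dioxane/H2O) gives {4,5-bis(benzyloxy)-2-[2-(3-methoxyphenyl)ethyl]phenyl}acetaldehyde F10.
- CH2=CHMgBr gives 1-{4,5-bis(benzyloxy)-2-[2-(3-methoxyphenyl)ethyl]phenyl}but-3-en-2-ol F11, and Dess–Martin oxidation comes back to the route at 10, bypassing 7 and 8.

## Further compounds

F1 | step 8 | 4-[2-(3-methoxyphenyl)ethyl]cyclohex-2-en-1-one (racemic) | O=C1CCC(CCc2cccc(OC)c2)C=C1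
F2 | step 8 | 2-iodo-4-[2-(3-methoxyphenyl)ethyl]cyclohex-2-en-1-one (racemic) | O=C1CCC(CCc2cccc(OC)c2)C=C1I
F3 | step 8 | 2-{4,5-bis(benzyloxy)-2-[2-(3-methoxyphenyl)ethyl]phenyl}-4,4,5,5-tetramethyl-1,3,2-dioxaborolane | COc1cccc(CCc2cc(OCc3ccccc3)c(OCc3ccccc3)cc2B2OC(C)(C)C(C)(C)O2)c1
F4 | step 6 | 1-{4,5-bis(benzyloxy)-2-[2-(3-methoxyphenyl)ethyl]phenyl}-4-(diethylamino)butan-2-one | CCN(CC)CCC(=O)Cc1cc(OCc2ccccc2)c(OCc2ccccc2)cc1CCc1cccc(OC)c1
F5 | step 6 | 4-{4,5-bis(benzyloxy)-2-[2-(3-methoxyphenyl)ethyl]phenyl}-N,N-diethyl-N-methyl-3-oxobutan-1-aminium iodide | CC[N+](C)(CC)CCC(=O)Cc1cc(OCc2ccccc2)c(OCc2ccccc2)cc1CCc1cccc(OC)c1.[I-]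
F6 | step 10 | 4',5'-bis(benzyloxy)-2',5-bis[2-(3-methoxyphenyl)ethyl]biphenyl-2-ol | COc1cccc(CCc2ccc(O)c(-c3cc(OCc4ccccc4)c(OCc4ccccc4)cc3CCc3cccc(OC)c3)c2)c1
F7 | step 10 | 3-{4,5-bis(benzyloxy)-2-[2-(3-methoxyphenyl)ethyl]phenyl}-5-[2-(3-methoxyphenyl)ethyl]cyclohexa-3,5-diene-1,2-dione | O=C1C(=O)C(c2cc(OCc3ccccc3)c(OCc3ccccc3)cc2CCc2cccc(OC)c2)=CC(CCc2cccc(OC)c2)=C1
F8 | step 9 | {[6-{4,5-bis(benzyloxy)-2-[2-(3-methoxyphenyl)ethyl]phenyl}-4-[2-(3-methoxyphenyl)ethyl]cyclohexa-1,5-dien-1-yl]oxy}trimethylsilane (racemic) | C[Si](C)(C)OC1=CCC(CCc2cccc(OC)c2)C=C1c1cc(OCc2ccccc2)c(OCc2ccccc2)cc1CCc1cccc(OC)c1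
F9 | step 4 | 1,2-bis(benzyloxy)-4-[2-(3-methoxyphenyl)ethyl]-5-(prop-2-en-1-yl)benzene | C=CCc1cc(OCc2ccccc2)c(OCc2ccccc2)cc1CCc1cccc(OC)c1
F10 | step 4 | {4,5-bis(benzyloxy)-2-[2-(3-methoxyphenyl)ethyl]phenyl}acetaldehyde | O=CCc1cc(OCc2ccccc2)c(OCc2ccccc2)cc1CCc1cccc(OC)c1
F11 | step 4 | 1-{4,5-bis(benzyloxy)-2-[2-(3-methoxyphenyl)ethyl]phenyl}but-3-en-2-ol (racemic) | C=CC(O)Cc1cc(OCc2ccccc2)c(OCc2ccccc2)cc1CCc1cccc(OC)c1
A1 | alternative 1 | 3,4-bis(benzyloxy)-6-[2-(3-methoxyphenyl)ethyl]-2H-pyran-2-one | O=c1oc(CCc2cccc(OC)c2)cc(OCc2ccccc2)c1OCc1ccccc1
A2 | alternative 1 | methyl 3-{4,5-bis(benzyloxy)-2-[2-(3-methoxyphenyl)ethyl]phenyl}prop-2-ynoate | COC(=O)C#Cc1cc(OCc2ccccc2)c(OCc2ccccc2)cc1CCc1cccc(OC)c1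
A3 | alternative 1 | methyl 4',5,5',6-tetrakis(benzyloxy)-2',3-bis[2-(3-methoxyphenyl)ethyl]biphenyl-2-carboxylate | COC(=O)c1c(CCc2cccc(OC)c2)cc(OCc2ccccc2)c(OCc2ccccc2)c1-c1cc(OCc2ccccc2)c(OCc2ccccc2)cc1CCc1cccc(OC)c1
A4 | alternative 2 | biphenyl-2,3,3',4'-tetraol | Oc1ccc(-c2cccc(O)c2O)cc1O
A5 | alternative 2 | 3-methoxyphenylacetic acid | COc1cccc(CC(=O)O)c1
A6 | alternative 2 | 1-{2,3,3',4'-tetrahydroxy-6'-[(3-methoxyphenyl)acetyl]biphenyl-5-yl}-2-(3-methoxyphenyl)ethan-1-one | COc1cccc(CC(=O)c2cc(O)c(O)c(-c3cc(O)c(O)cc3C(=O)Cc3cccc(OC)c3)c2)c1
A7 | alternative 3 | 3,3',4'-tris(benzyloxy)-5-[2-(3-methoxyphenyl)ethyl]biphenyl-2-ol | COc1cccc(CCc2cc(OCc3ccccc3)c(O)c(-c3ccc(OCc4ccccc4)c(OCc4ccccc4)c3)c2)c1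
A8 | alternative 3 | 1-(2,2-dimethoxyethyl)-3-methoxybenzene (3-methoxyphenylacetaldehyde dimethyl acetal) | COc1cccc(CC(OC)OC)c1
A9 | alternative 3 | 4,8,9-tris(benzyloxy)-6-(3-methoxybenzyl)-2-[2-(3-methoxyphenyl)ethyl]-6H-benzo[c]chromene (racemic) | COc1cccc(CC2Oc3c(OCc4ccccc4)cc(CCc4cccc(OC)c4)cc3-c3cc(OCc4ccccc4)c(OCc4ccccc4)cc32)c1
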